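**Retrosynthetic overview**

1. Target 22 ⇐ hydrogenolysis of three benzyl ethers ⇐ (R)-isoflavanone 21 ⇐ re-oxidation at C4 ⇐ cis-(3R,4R)-isoflavan-4-ol 20 ⇐ asymmetric transfer hydrogenation with dynamic kinetic resolution (sets C3) ⇐ tribenzyl isoflavone 18.
2. Isoflavone 18 ⇐ one-carbon ring expansion: the pyranone ring O1–C2–C3–C4–C4a–C8a is made from the furan ring O1–C2–C3–C3a–C7a of 3-silyloxybenzofuran 10 by insertion of the aryl(chloro)carbene carbon of diazirine 15 between C2 and the O-bearing carbon; it arrives as C3 with the B ring already on it.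
3. Enabling feature: in the target, C3 is the one ring carbon that carries the B ring, and it lies between the O1-bound C2 and the A-ring-bound carbonyl C4. Removing it leaves exactly the C2=C3 enol ether of a benzofuran-3-ol whose oxygen is the future C4=O, so the insertion is regiochemically unambiguous.
4. 10 ⇐ benzofuranone 9 ⇐ Friedel–Crafts closure of aryloxyacetic acid 7 ⇐ C2v-symmetric phenol 6 ⇐ Dakin-type oxidation ⇐ 4-O-methylgallic acid 1; 15 ⇐ amidine 14 ⇐ nitrile 12 ⇐ aldehyde 11.
5. Ring order: A and B rings are bought; the furanone ring is closed in step 6 and expanded to the pyranone ring in step 11; the stereocenter is installed afterwards in step 12.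

Key step: step 11

Assumption: 1 and 11 are taken as purchasable; 16, 17 and 19 are transient, racemic or achiral, and are drawn without configuration; CIP analysis of the target SMILES gives (3R).

**Route**

Step 1
Reactants: 1 3,5-dihydroxy-4-methoxybenzoic acid
Product: 2 benzyl 3,5-bis(benzyloxy)-4-methoxybenzoate
Conditions: BnBr (3.3 equiv), K2CO3, DMF, 60 °C
Reagents that add atoms: benzyl bromide, BrCc1ccccc1
Why: Williamson etherification of both phenols together with carboxylate O-alkylation (SN2) should protect all three acidic sites in one operation.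

Step 2
Reactants: 2 benzyl 3,5-bis(benzyloxy)-4-methoxybenzoate
Product: 3 [3,5-bis(benzyloxy)-4-methoxyphenyl]methanol
Conditions: LiAlH4, THF, 0 °C to rt
Reagents that add atoms: none
Why: Hydride reduction of the benzyl ester should give the primary benzylic alcohol while aryl benzyl ethers are inert to LiAlH4.

Step 3
Reactants: 3 [3,5-bis(benzyloxy)-4-methoxyphenyl]methanol
Product: 4 3,5-bis(benzyloxy)-4-methoxybenzaldehyde
Conditions: MnO2, CH2Cl2, rt
Reagents that add atoms: none
Why: Activated MnO2 oxidises benzylic alcohols selectively to the aldehyde without over-oxidation.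

Step 4
Reactants: 4 3,5-bis(benzyloxy)-4-methoxybenzaldehyde
Product: 6 3,5-bis(benzyloxy)-4-methoxyphenol, via aryl formate 5 (not isolated)
Conditions: mCPBA, CH2Cl2, 0 °C to rt; then K2CO3 (cat.), MeOH, rt
Reagents that add atoms: mCPBA, OOC(=O)c1cccc(Cl)c1
Why: Baeyer–Villiger (Dakin-type) oxidation, in which the electron-rich trialkoxyaryl group migrates in the Criegee intermediate to give the formate, which mild methanolysis should cleave to the phenol.

Step 5
Reactants: 6 3,5-bis(benzyloxy)-4-methoxyphenol
Product: 7 2-[3,5-bis(benzyloxy)-4-methoxyphenoxy]acetic acid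
Conditions: BrCH2CO2H, NaH (2.2 equiv), THF/DMF, 0 to 60 °C; aq. HCl work-up
Reagents that add atoms: bromoacetic acid, OC(=O)CBr
Why: Williamson O-alkylation of the sodium phenoxide by bromoacetate (SN2), with the acid masked in situ as its sodium salt.

Step 6
Reactants: 7 2-[3,5-bis(benzyloxy)-4-methoxyphenoxy]acetic acid
Product: 9 4,6-bis(benzyloxy)-5-methoxybenzofuran-3(2H)-one, via mixed trifluoroacetic anhydride 8 (not isolated)
Conditions: TFAA, H3PO4 (cat.), CH2Cl2, 0 °C to rt
Reagents that add atoms: none
Why: Intramolecular Friedel–Crafts acylation through the mixed anhydride; the two ortho positions of the C2v-symmetric ring are equivalent and activated by three alkoxy groups, so only one benzofuranone can form and no metal Lewis acid threatens the benzyl ethers.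

Step 7
Reactants: 9 4,6-bis(benzyloxy)-5-methoxybenzofuran-3(2H)-one
Product: 10 [4,6-bis(benzyloxy)-5-methoxybenzofuran-3-yl]oxy(tert-butyl)dimethylsilane
Conditions: TBSOTf, Et3N, CH2Cl2, 0 °C
Reagents that add atoms: tert-butyldimethylsilyl triflate, CC(C)(C)[Si](C)(C)OS(=O)(=O)C(F)(F)F
Why: Silyl enol ether formation (soft enolisation and O-silylation) is driven by aromatisation to the benzofuran and should give the electron-rich C2=C3 enol ether needed for the carbene.

Step 8
Reactants: 11 3-(benzyloxy)-4,5-dimethoxybenzaldehyde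
Product: 12 3-(benzyloxy)-4,5-dimethoxybenzonitrile
Conditions: I2, aq. NH3, THF, rt
Reagents that add atoms: ammonia, N
Why: Oxidative aldehyde-to-nitrile conversion (aldimine formation, N-iodination, loss of HI), which tolerates alkoxyarenes.

Step 9
Reactants: 12 3-(benzyloxy)-4,5-dimethoxybenzonitrile
Product: 14 3-(benzyloxy)-4,5-dimethoxybenzamidine hydrochloride, via lithium bis(silyl)amidinate 13 (not isolated)
Conditions: LiHMDS, THF, 0 °C to rt; then HCl (4 M in dioxane), 0 °C
Reagents that add atoms: lithium bis(trimethylsilyl)amide, [Li]N([Si](C)(C)C)[Si](C)(C)C; hydrogen chloride, Cl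
Why: Addition of the silylamide to the nitrile followed by protodesilylation with HCl is the standard amidine synthesis from benzonitriles.

Step 10
Reactants: 14 3-(benzyloxy)-4,5-dimethoxybenzamidine hydrochloride
Product: 15 3-[3-(benzyloxy)-4,5-dimethoxyphenyl]-3-chloro-3H-diazirine
Conditions: aq. NaOCl, LiCl, DMSO/pentane, 0 °C to rt
Reagents that add atoms: sodium hypochlorite, [Na+].[O-]Cl; lithium chloride, [Li+].[Cl-]
Why: Graham oxidation, in which double N-chlorination, base-induced N–N closure and SN2' return of chloride should give the 3-aryl-3-chlorodiazirine.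

Step 11
Reactants: 10 [4,6-bis(benzyloxy)-5-methoxybenzofuran-3-yl]oxy(tert-butyl)dimethylsilane; 15 3-[3-(benzyloxy)-4,5-dimethoxyphenyl]-3-chloro-3H-diazirine
Product: 18 5,7-bis(benzyloxy)-3-[3-(benzyloxy)-4,5-dimethoxyphenyl]-6-methoxy-4H-chromen-4-one, via chlorocyclopropane adduct 16 (not isolated), via 4-silyloxychromenylium chloride 17 (not isolated)
Conditions: 15 (2 equiv, slow addition), Na2CO3, MeCN, 60 °C, dark
Reagents that add atoms: none
Why: Proposed new method: thermolysis of 15 releases N2 and the singlet aryl(chloro)carbene, which should cyclopropanate the C2=C3 enol-ether bond of 10 to give 16; chloride ionisation with disrotatory 2π-electrocyclic opening of the cyclopropyl cation then cleaves the old C2–C3 bond to give the 3-aryl-4-silyloxybenzopyrylium chloride 17, which chloride desilylates to the chromone carbonyl. The closest known reaction type is the Ciamician–Dennstedt-type carbon-atom insertion of aryl(chloro)carbenes from chlorodiazirines into indoles and pyrroles, together with the dihalocarbene ring expansions of benzofuran and of cyclic silyl enol ethers; aryl(chloro)carbene insertion into a 3-silyloxybenzofuran has not been shown. The six-membered ring is not closed by a cyclisation but arises from the bicyclo[3.1.0] adduct by cleavage of the shared bond (one-carbon expansion of the furan ring, 5 to 6), and no stereocenter is formed because the inserted carbon becomes sp2 (C3 is set in step 12). The step needs chemoselectivity for the enol-ether π bond over the alkoxyarenes and benzyl ethers, which the O1 and OSi donors on C2=C3 should secure, and it needs the aryl-bearing carbon to end next to the carbonyl, which the mechanism fixes because the carbene carbon can only end between the old C2 and C3. Only the adduct with Cl syn to the furan ring can open directly; the anti isomer is expected to equilibrate through the oxygen-stabilised zwitterion at 60 °C.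

Step 12
Reactants: 18 5,7-bis(benzyloxy)-3-[3-(benzyloxy)-4,5-dimethoxyphenyl]-6-methoxy-4H-chromen-4-one
Product: 20 (3R,4R)-5,7-bis(benzyloxy)-3-[3-(benzyloxy)-4,5-dimethoxyphenyl]-6-methoxychroman-4-ol, via racemic isoflavanone 19 (not isolated)
Conditions: RuCl[(R,R)-TsDPEN](p-cymene) (5 mol %), HCO2H/Et3N (5:2), EtOAc, 40 °C
Reagents that add atoms: none
Why: Noyori–Ikariya asymmetric transfer hydrogenation with dynamic kinetic resolution: Ru–H conjugate reduction gives the configurationally labile isoflavanone 19, the (R,R)-catalyst should set C4 as R as it does for aryl alkyl ketones, hydride delivery anti to the 3-aryl group makes the (3R)-enantiomer the fast-reacting one (cis product), and the slow enantiomer racemises through the enol under Et3N.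

Step 13
Reactants: 20 (3R,4R)-5,7-bis(benzyloxy)-3-[3-(benzyloxy)-4,5-dimethoxyphenyl]-6-methoxychroman-4-ol
Product: 21 (3R)-5,7-bis(benzyloxy)-3-[3-(benzyloxy)-4,5-dimethoxyphenyl]-6-methoxychroman-4-one
Conditions: Dess–Martin periodinane, CH2Cl2, 0 °C
Reagents that add atoms: none
Why: Dess–Martin oxidation of the secondary benzylic alcohol under non-basic conditions should remove the auxiliary C4 stereocenter without epimerising the α-aryl C3 stereocenter.

Step 14
Reactants: 21 (3R)-5,7-bis(benzyloxy)-3-[3-(benzyloxy)-4,5-dimethoxyphenyl]-6-methoxychroman-4-one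
Product: 22 (3R)-5,7-dihydroxy-3-(3-hydroxy-4,5-dimethoxyphenyl)-6-methoxychroman-4-one (CNP0258659.1)
Conditions: H2 (1 atm), 10% Pd/C, EtOAc/THF, rt
Reagents that add atoms: none
Why: Pd-catalysed hydrogenolysis of the three benzyl ethers under neutral conditions should leave the base-labile C3 stereocenter intact, and the 5-OH-chelated aryl ketone resists reduction.

**Compound list**

1 | 3,5-dihydroxy-4-methoxybenzoic acid (4-O-methylgallic acid) | COc1c(O)cc(cc1O)C(=O)O | starting material
2 | benzyl 3,5-bis(benzyloxy)-4-methoxybenzoate | COc1c(OCc2ccccc2)cc(cc1OCc1ccccc1)C(=O)OCc1ccccc1 | intermediate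
3 | [3,5-bis(benzyloxy)-4-methoxyphenyl]methanol | COc1c(OCc2ccccc2)cc(CO)cc1OCc1ccccc1 | intermediate
4 | 3,5-bis(benzyloxy)-4-methoxybenzaldehyde | COc1c(OCc2ccccc2)cc(C=O)cc1OCc1ccccc1 | intermediate
5 | 3,5-bis(benzyloxy)-4-methoxyphenyl formate | COc1c(OCc2ccccc2)cc(OC=O)cc1OCc1ccccc1 | intermediate (not isolated)
6 | 3,5-bis(benzyloxy)-4-methoxyphenol | COc1c(OCc2ccccc2)cc(O)cc1OCc1ccccc1 | intermediate
7 | 2-[3,5-bis(benzyloxy)-4-methoxyphenoxy]acetic acid | COc1c(OCc2ccccc2)cc(OCC(=O)O)cc1OCc1ccccc1 | intermediate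
8 | 2-[3,5-bis(benzyloxy)-4-methoxyphenoxy]acetic trifluoroacetic anhydride | COc1c(OCc2ccccc2)cc(OCC(=O)OC(=O)C(F)(F)F)cc1OCc1ccccc1 | intermediate (not isolated)
9 | 4,6-bis(benzyloxy)-5-methoxybenzofuran-3(2H)-one | COc1c(OCc2ccccc2)cc2OCC(=O)c2c1OCc1ccccc1 | intermediate
10 | [4,6-bis(benzyloxy)-5-methoxybenzofuran-3-yl]oxy(tert-butyl)dimethylsilane | COc1c(OCc2ccccc2)cc2occ(O[Si](C)(C)C(C)(C)C)c2c1OCc1ccccc1 | intermediate
11 | 3-(benzyloxy)-4,5-dimethoxybenzaldehyde | COc1cc(C=O)cc(OCc2ccccc2)c1OC | starting material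
12 | 3-(benzyloxy)-4,5-dimethoxybenzonitrile | COc1cc(C#N)cc(OCc2ccccc2)c1OC | intermediate
13 | lithium N,N'-bis(trimethylsilyl)-3-(benzyloxy)-4,5-dimethoxybenzamidinate | COc1cc(C(=N[Si](C)(C)C)N([Li])[Si](C)(C)C)cc(OCc2ccccc2)c1OC | intermediate (not isolated)
14 | 3-(benzyloxy)-4,5-dimethoxybenzamidine hydrochloride | Cl.COc1cc(C(N)=N)cc(OCc2ccccc2)c1OC | intermediate
15 | 3-[3-(benzyloxy)-4,5-dimethoxyphenyl]-3-chloro-3H-diazirine | COc1cc(C2(Cl)N=N2)cc(OCc2ccccc2)c1OC | intermediate
16 | 3,5-bis(benzyloxy)-1-[3-(benzyloxy)-4,5-dimethoxyphenyl]-6b-(tert-butyldimethylsilyloxy)-1-chloro-4-methoxy-1a,6b-dihydro-1H-cyclopropa[b]benzofuran (racemic, both C1 epimers) | COc1cc(C2(Cl)C3Oc4cc(OCc5ccccc5)c(OC)c(OCc5ccccc5)c4C23O[Si](C)(C)C(C)(C)C)cc(OCc2ccccc2)c1OC | intermediate (not isolated)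
17 | 5,7-bis(benzyloxy)-3-[3-(benzyloxy)-4,5-dimethoxyphenyl]-4-(tert-butyldimethylsilyloxy)-6-methoxychromenylium chloride | COc1cc(-c2c[o+]c3cc(OCc4ccccc4)c(OC)c(OCc4ccccc4)c3c2O[Si](C)(C)C(C)(C)C)cc(OCc2ccccc2)c1OC.[Cl-] | intermediate (not isolated)
18 | 5,7-bis(benzyloxy)-3-[3-(benzyloxy)-4,5-dimethoxyphenyl]-6-methoxy-4H-chromen-4-one | COc1cc(C2=COc3cc(OCc4ccccc4)c(OC)c(OCc4ccccc4)c3C2=O)cc(OCc2ccccc2)c1OC | intermediate
19 | rac-5,7-bis(benzyloxy)-3-[3-(benzyloxy)-4,5-dimethoxyphenyl]-6-methoxychroman-4-one | COc1cc(C2COc3cc(OCc4ccccc4)c(OC)c(OCc4ccccc4)c3C2=O)cc(OCc2ccccc2)c1OC | intermediate (not isolated)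
20 | (3R,4R)-5,7-bis(benzyloxy)-3-[3-(benzyloxy)-4,5-dimethoxyphenyl]-6-methoxychroman-4-ol (3,4-cis) | COc1cc([C@@H]2COc3cc(OCc4ccccc4)c(OC)c(OCc4ccccc4)c3[C@@H]2O)cc(OCc2ccccc2)c1OC | intermediate
21 | (3R)-5,7-bis(benzyloxy)-3-[3-(benzyloxy)-4,5-dimethoxyphenyl]-6-methoxychroman-4-one | COc1cc([C@@H]2COc3cc(OCc4ccccc4)c(OC)c(OCc4ccccc4)c3C2=O)cc(OCc2ccccc2)c1OC | intermediate
22 | (3R)-5,7-dihydroxy-3-(3-hydroxy-4,5-dimethoxyphenyl)-6-methoxychroman-4-one | COc1cc([C@@H]2COc3cc(O)c(OC)c(O)c3C2=O)cc(O)c1OC | target

**Step count and risks**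

Total step count: 14. Longest linear sequence: 11 steps (steps 1–7 and 11–14); the diazirine branch is 3 steps (8–10).

Steps most likely to fail:

1. Step 11 (proposed new method). The carbene may be diverted into azine formation or addition to the alkoxyarenes, the silyl enol ether may be desilylated back to 9 before it is trapped, or the cyclopropane epimer with Cl anti to the furan ring may fail to open. Fallback with known chemistry, setting out from 10: dibromocarbene addition (CHBr3, KOtBu, pentane, −20 °C to rt), the established dihalocarbene one-carbon ring expansion of silyl enol ethers, should give 5,7-bis(benzyloxy)-3-bromo-6-methoxy-4H-chromen-4-one F1. The aryl partner would be made from purchasable 5-bromo-2,3-dimethoxyphenol by benzylation (BnBr, K2CO3, DMF) to 1-(benzyloxy)-5-bromo-2,3-dimethoxybenzene F2, then Br/Li exchange and borylation (n-BuLi, B(OiPr)3, THF, −78 °C; aq. HCl) to [3-(benzyloxy)-4,5-dimethoxyphenyl]boronic acid F3. Suzuki–Miyaura coupling of F1 with F3 (Pd(dppf)Cl2, K2CO3, dioxane/H2O, 80 °C) comes back to the route at 18.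

2. Step 12. With the ketone flanked by the 5-benzyloxy group, carbonyl reduction may outrun racemisation of the intermediate ketone (incomplete dynamic kinetic resolution, eroded cis selectivity and ee), or the reduction may stall at the ketone stage. Fallback, setting out from 18: 1,4-reduction with L-Selectride (THF, −78 °C) and trapping of the enolate with TMSCl/Et3N should give the silyl enol ether 5,7-bis(benzyloxy)-3-[3-(benzyloxy)-4,5-dimethoxyphenyl]-6-methoxy-4-(trimethylsilyloxy)-2H-chromene F4. Catalytic enantioselective protonation of F4 (BINOL-derived N-triflyl thiophosphoramide, PhOH as proton source, toluene, rt; catalyst enantiomer chosen to deliver 3R), a known reaction type for silyl enol ethers of 2-aryl cyclic ketones, comes back to the route at 21 and bypasses 20 and step 13.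

3. Step 6. Closure of the strained five-membered ketone may be slow, so that trifluoroacetylation of the arene or acid-induced loss of a benzyl ether competes. Fallback, setting out from 6: Houben–Hoesch acylation with chloroacetonitrile (ZnCl2, HCl, Et2O, 0 °C; then H2O, reflux) should give 1-[4,6-bis(benzyloxy)-2-hydroxy-5-methoxyphenyl]-2-chloroethan-1-one F5. Intramolecular Williamson closure of F5 (NaOAc, EtOH, reflux) comes back to the route at 9 and bypasses 7.

**Further compounds**

F1 | step 11 | 5,7-bis(benzyloxy)-3-bromo-6-methoxy-4H-chromen-4-one | COc1c(OCc2ccccc2)cc2OC=C(Br)C(=O)c2c1OCc1ccccc1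
F2 | step 11 | 1-(benzyloxy)-5-bromo-2,3-dimethoxybenzene | COc1cc(Br)cc(OCc2ccccc2)c1OC
F3 | step 11 | [3-(benzyloxy)-4,5-dimethoxyphenyl]boronic acid | COc1cc(B(O)O)cc(OCc2ccccc2)c1OC
F4 | step 12 | 5,7-bis(benzyloxy)-3-[3-(benzyloxy)-4,5-dimethoxyphenyl]-6-methoxy-4-(trimethylsilyloxy)-2H-chromene | COc1cc(C2=C(O[Si](C)(C)C)c3c(OCc4ccccc4)c(OC)c(OCc4ccccc4)cc3OC2)cc(OCc2ccccc2)c1OC
F5 | step 6 | 1-[4,6-bis(benzyloxy)-2-hydroxy-5-methoxyphenyl]-2-chloroethan-1-one | COc1c(OCc2ccccc2)cc(O)c(C(=O)CCl)c1OCc1ccccc1
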